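C1 is the quaternary ring-fusion carbon bearing CH3, C4 the carbinol carbon bearing isopropyl, C5 the ring-fusion CH, C6 the acyloxy carbon and C8=C9 the alkene of ring B; ring A is C1–C5.
The retrosynthesis cuts, in order, the C6–O acyl bond, C8=C9 (ring B), C6–C7 (methallyl), C1–C10 (allyl) and C1=C5 of a cyclopentene carbaldehyde that traces back to the six-membered ring of (S)-terpinen-4-ol.
Ring B is a cycloheptene with one trisubstituted alkene, C8=C9, separated from C1, C4, C5 and C6 by the methylene groups C10 and C7, so it can be closed there by metathesis once ring A and all four stereocentres are in place.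
In the forward direction, ring A arises by ozonolysis and aldol recyclisation, allyl reaches C1 by 1,2-addition and oxy-Cope shift, methallyl is added to C6, ring B closes by metathesis and the p-coumarate is attached last.
C4 comes from terpinen-4-ol, a reagent-set auxiliary carbinol at C6 relays to C1 through the oxy-Cope chair, C5 follows C4 by equilibration, and C6 is set by chelation to the C4 alkoxide.

Key step: step 8

Assumption: (S)-(+)-terpinen-4-ol is used as a single enantiomer (commercial material enriched if necessary), because C4 of the target is taken from it unchanged.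

Step 1
Reactants: 1 (S)-terpinen-4-ol
Product: 2 (S)-terpinen-4-yl triethylsilyl ether
Conditions: Et3SiOTf, 2,6-lutidine, CH2Cl2, 0 °C to rt
Reagents that add atoms: triethylsilyl trifluoromethanesulfonate, CC[Si](CC)(CC)OS(=O)(=O)C(F)(F)F
Why: Silylation with a silyl triflate and a hindered pyridine base reaches even this tertiary alcohol without touching C4, and the ether keeps the oxygen from forming a hemiketal or leaving as water once it sits β to the aldehyde of steps 2 and 3.

Step 2
Reactants: 2 (S)-terpinen-4-yl triethylsilyl ether
Product: 4 (S)-3-isopropyl-6-oxo-3-(triethylsilyloxy)heptanal, via secondary ozonide 3 (not isolated)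
Conditions: O3, CH2Cl2, −78 °C; PPh3, −78 °C to rt
Reagents that add atoms: ozone, [O-][O+]=O
Why: Ozonolysis with reductive work-up cleaves the only alkene to the methyl ketone (C1) and the aldehyde (C6), the silyl ether and C4 being inert to ozone.

Step 3
Reactants: 4 (S)-3-isopropyl-6-oxo-3-(triethylsilyloxy)heptanal
Product: 5 (R)-5-isopropyl-2-methyl-5-(triethylsilyloxy)cyclopent-1-ene-1-carbaldehyde
Conditions: piperidine (0.2 equiv), AcOH (0.2 equiv), toluene, 60 °C
Reagents that add atoms: none
Why: Intramolecular aldol condensation through the piperidine enamine of the aldehyde (5-enolexo attack of C5 on the methyl ketone C1, then loss of water) gives the cyclopentene carbaldehyde rather than the acetylcyclopentene formed under hydroxide, and the mild buffer together with the poor leaving ability of the hindered silyloxy group should hold back β-elimination at C4.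

Step 4
Reactants: 5 (R)-5-isopropyl-2-methyl-5-(triethylsilyloxy)cyclopent-1-ene-1-carbaldehyde; 6 (−)-B-allyldiisopinocampheylborane
Product: 8 (S)-1-[(R)-5-isopropyl-2-methyl-5-(triethylsilyloxy)cyclopent-1-en-1-yl]but-3-en-1-ol, via borinic ester 7 (not isolated)
Conditions: Et2O, −78 °C to rt; NaOH, H2O2, H2O, 0 °C
Reagents that add atoms: none
Why: Brown allylboration runs through a closed Zimmerman–Traxler chair in which the isopinocampheyl groups derived from (+)-α-pinene send allyl to the Si face of the aldehyde, so the auxiliary C6 carbinol should form as S under reagent control whatever the bias of C4.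

Step 5
Reactants: 8 (S)-1-[(R)-5-isopropyl-2-methyl-5-(triethylsilyloxy)cyclopent-1-en-1-yl]but-3-en-1-ol
Product: 9 (R)-2-[(S)-1-hydroxybut-3-en-1-yl]-1-isopropyl-3-methylcyclopent-2-en-1-ol
Conditions: Bu4NF, THF, rt to 40 °C
Reagents that add atoms: none
Why: Fluoride cleaves the Si–O bond and frees the C4 hydroxyl, which is needed because a silyl group would migrate to the C6 alkoxide in step 6 and because the free oxygen is the control element of steps 6 and 7, and no stereocentre is touched.

Step 6
Reactants: 9 (R)-2-[(S)-1-hydroxybut-3-en-1-yl]-1-isopropyl-3-methylcyclopent-2-en-1-ol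
Product: 12 (1R,2R,5R)-2-allyl-5-hydroxy-5-isopropyl-2-methylcyclopentane-1-carbaldehyde (CHO cis to OH and CH3; trans to allyl and isopropyl), via dipotassium enolate alkoxide 10 (not isolated), via C5-epimeric aldehyde 11 (not isolated)
Conditions: KH (3 equiv), THF, 0 °C to reflux; AcOH, −78 °C; then 1,8-diazabicyclo[5.4.0]undec-7-ene (0.1 equiv), CH2Cl2, 0 °C
Reagents that add atoms: none
Why: Anionic oxy-Cope rearrangement in which the dipotassium dialkoxide, used without crown ether, should react through a chair whose potassium bridges the C6 and C4 oxygens, so that C6–O points to C4, C6–H faces the C1 methyl group (least allylic 1,3-strain) and the allyl chain of the (S)-carbinol lies over the ring face bearing isopropyl, which sets C1 as R, while the dianion can neither expel oxide nor cleave by retro-aldol, and the later amine-base equilibration moves the formyl group at C5 to the face of the C4 hydroxyl, hydrogen-bonded to it and trans to isopropyl and allyl, which is the more stable epimer.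

Step 7
Reactants: 12 (1R,2R,5R)-2-allyl-5-hydroxy-5-isopropyl-2-methylcyclopentane-1-carbaldehyde; 13 2-methylallylmagnesium chloride
Product: 14 (1R,2S,3R)-3-allyl-2-[(S)-1-hydroxy-3-methylbut-3-en-1-yl]-1-isopropyl-3-methylcyclopentan-1-ol
Conditions: 13 (3 equiv), THF, −78 °C; aq NH4Cl
Reagents that add atoms: none
Why: Chelation-controlled (Cram chelate) Grignard addition in which the first equivalent turns the C4 hydroxyl into a magnesium alkoxide that binds the aldehyde oxygen in a six-membered chelate cis-fused to ring A, so that the next equivalent attacks the exposed face turned away from ring A, over C5–H, and sets C6 as S faster than the cold magnesium aldolate can cleave.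

Step 8
Reactants: 14 (1R,2S,3R)-3-allyl-2-[(S)-1-hydroxy-3-methylbut-3-en-1-yl]-1-isopropyl-3-methylcyclopentan-1-ol
Product: 15 jaeschkeanadiol [(3R,3aS,4S,8aR)-3-isopropyl-6,8a-dimethyl-1,2,3,3a,4,5,8,8a-octahydroazulene-3,4-diol]
Conditions: (H2IMes)(PCy3)Cl2Ru=CHPh (second-generation Grubbs catalyst, 5 mol%), CH2Cl2 (2 mM), reflux
Reagents that add atoms: none
Why: Ring-closing olefin metathesis by the Chauvin mechanism: the benzylidene first exchanges with the monosubstituted alkene of the C1 allyl arm, the resulting alkylidene at C9 adds across the 1,1-disubstituted alkene at C8 in an intramolecular [2+2] step, and cycloreversion of the ruthenacyclobutane releases the C8=C9 bond and a methylidene that carries the chain while ethene escapes. The closest known reaction type is the closure of 1,8-dienes built from one terminal and one 1,1-disubstituted alkene to trisubstituted cycloheptenes, hydroazulenes included. Ring B closes as a seven-membered carbocycle by joining the ends of the two arms on the neighbouring carbons C1 and C5, and the ring size allows only the Z alkene. No stereocentre is formed, and C1, C4, C5 and C6 are insulated from the reacting carbons by C10 and C7. The step needs chemoselective loading on the allyl group and cyclisation rather than oligomerisation; the steric gap between the two alkenes secures the first, and the vicinal trans arms, the fully substituted C1 and C4 beside them and high dilution secure the second. The two free hydroxyl groups are tolerated by this catalyst, so no protecting group has to be carried through the step.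

Step 9
Reactants: 16 p-coumaric acid
Product: 18 (E)-3-[4-(tert-butyldimethylsilyloxy)phenyl]acrylic acid, via bis-silyl derivative 17 (not isolated)
Conditions: t-BuMe2SiCl (2.5 equiv), imidazole, DMF, rt; then AcOH–THF–H2O, rt
Reagents that add atoms: tert-butyldimethylsilyl chloride, CC(C)(C)[Si](C)(C)Cl
Why: Silylation of both acidic OH groups followed by selective hydrolysis of the labile silyl ester leaves the acid-stable aryl silyl ether and the E alkene untouched, so the phenol cannot compete in the esterification.

Step 10
Reactants: 15 jaeschkeanadiol; 18 (E)-3-[4-(tert-butyldimethylsilyloxy)phenyl]acrylic acid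
Product: 19 jaeschkeanadiol 6-O-[(E)-4-(tert-butyldimethylsilyloxy)cinnamate]
Conditions: N,N'-dicyclohexylcarbodiimide, 4-(dimethylamino)pyridine, CH2Cl2, rt
Reagents that add atoms: none
Why: Steglich esterification acylates only the secondary C6 hydroxyl, because the tertiary C4 hydroxyl next to isopropyl is inert to the acylpyridinium ion, and C6 keeps its configuration since its C–O bond is not broken.

Step 11
Reactants: 19 jaeschkeanadiol 6-O-[(E)-4-(tert-butyldimethylsilyloxy)cinnamate]
Product: 20 jaeschkeanadiol 6-O-(E)-p-coumarate (CNP0265426.1)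
Conditions: Bu4NF, AcOH, THF, 0 °C
Reagents that add atoms: none
Why: Fluoride-induced cleavage of the aryl silyl ether is fast at low temperature, and the acetic acid buffer protonates the phenoxide so that the hindered ester, the alkenes and the four stereocentres stay untouched.

Compound list
1 | (S)-terpinen-4-ol | CC1=CC[C@](O)(C(C)C)CC1 | starting material
2 | (S)-terpinen-4-yl triethylsilyl ether | CC1=CC[C@](O[Si](CC)(CC)CC)(C(C)C)CC1 | intermediate
3 | secondary ozonide of 2 (both bridgehead diastereomers) | CC12CC[C@@](O[Si](CC)(CC)CC)(C(C)C)CC(OO1)O2 | intermediate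
4 | (S)-3-isopropyl-6-oxo-3-(triethylsilyloxy)heptanal | CC(=O)CC[C@@](O[Si](CC)(CC)CC)(C(C)C)CC=O | intermediate
5 | (R)-5-isopropyl-2-methyl-5-(triethylsilyloxy)cyclopent-1-ene-1-carbaldehyde | CC1=C(C=O)[C@](O[Si](CC)(CC)CC)(C(C)C)CC1 | intermediate
6 | (−)-B-allyldiisopinocampheylborane | C=CCB([C@@H]1C[C@@H]2C[C@H]([C@H]1C)C2(C)C)[C@@H]1C[C@@H]2C[C@H]([C@H]1C)C2(C)C | starting material
7 | diisopinocampheylborinic ester of 8 | C=CC[C@H](OB([C@@H]1C[C@@H]2C[C@H]([C@H]1C)C2(C)C)[C@@H]1C[C@@H]2C[C@H]([C@H]1C)C2(C)C)C1=C(C)CC[C@@]1(O[Si](CC)(CC)CC)C(C)C | intermediate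
8 | (S)-1-[(R)-5-isopropyl-2-methyl-5-(triethylsilyloxy)cyclopent-1-en-1-yl]but-3-en-1-ol | C=CC[C@H](O)C1=C(C)CC[C@@]1(O[Si](CC)(CC)CC)C(C)C | intermediate
9 | (R)-2-[(S)-1-hydroxybut-3-en-1-yl]-1-isopropyl-3-methylcyclopent-2-en-1-ol | C=CC[C@H](O)C1=C(C)CC[C@@]1(O)C(C)C | intermediate
10 | dipotassium enolate alkoxide of 12 (enolate oxygen cis to C4) | C=CC[C@@]1(C)CC[C@@]([O-])(C(C)C)/C1=C\[O-].[K+].[K+] | intermediate
11 | (1S,2R,5R)-2-allyl-5-hydroxy-5-isopropyl-2-methylcyclopentane-1-carbaldehyde (C5 epimer of 12) | C=CC[C@@]1(C)CC[C@@](O)(C(C)C)[C@H]1C=O | intermediate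
12 | (1R,2R,5R)-2-allyl-5-hydroxy-5-isopropyl-2-methylcyclopentane-1-carbaldehyde | C=CC[C@@]1(C)CC[C@@](O)(C(C)C)[C@@H]1C=O | intermediate
13 | 2-methylallylmagnesium chloride | C=C(C)C[Mg]Cl | starting material
14 | (1R,2S,3R)-3-allyl-2-[(S)-1-hydroxy-3-methylbut-3-en-1-yl]-1-isopropyl-3-methylcyclopentan-1-ol (metathesis precursor) | C=CC[C@@]1(C)CC[C@@](O)(C(C)C)[C@@H]1[C@@H](O)CC(C)=C | intermediate
15 | jaeschkeanadiol (metathesis product; trans-fused hydroazulene diol) | CC1=CC[C@@]2(C)CC[C@@](O)(C(C)C)[C@@H]2[C@@H](O)C1 | intermediate
16 | p-coumaric acid | O=C(O)/C=C/c1ccc(O)cc1 | starting material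
17 | tert-butyldimethylsilyl (E)-3-[4-(tert-butyldimethylsilyloxy)phenyl]acrylate | CC(C)(C)[Si](C)(C)OC(=O)/C=C/c1ccc(O[Si](C)(C)C(C)(C)C)cc1 | intermediate
18 | (E)-3-[4-(tert-butyldimethylsilyloxy)phenyl]acrylic acid | O=C(O)/C=C/c1ccc(O[Si](C)(C)C(C)(C)C)cc1 | intermediate
19 | jaeschkeanadiol 6-O-[(E)-4-(tert-butyldimethylsilyloxy)cinnamate] | CC1=CC[C@@]2(C)CC[C@@](O)(C(C)C)[C@@H]2[C@@H](OC(=O)/C=C/c2ccc(O[Si](C)(C)C(C)(C)C)cc2)C1 | intermediate
20 | (3R,3aS,4S,8aR)-3-hydroxy-3-isopropyl-6,8a-dimethyl-1,2,3,3a,4,5,8,8a-octahydroazulen-4-yl (E)-3-(4-hydroxyphenyl)acrylate | CC1=CC[C@@]2(C)CC[C@@](O)(C(C)C)[C@@H]2[C@@H](OC(=O)/C=C/c2ccc(O)cc2)C1 | target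

Total step count: 11. Longest linear sequence: 10 steps (steps 1–8, 10 and 11).

Steps most likely to fail

Step 6.
- **What may go wrong:** The potassium bridge between the two oxygens may be lost in solution, which frees rotation about C5–C6 and lets allyl reach the wrong face of C1. The shift onto a tetrasubstituted alkene may also be slow, and the amine-base equilibration at C5 may be accompanied by retro-aldol opening of ring A.
- **Fallback:** It sets out from diol 9 and replaces the ionic bridge by a covalent tether. t-Bu2Si(OTf)2 and 2,6-lutidine give the cyclic di-tert-butylsilylene acetal F1. Its six-membered dioxasilinane ring holds C6–O next to C4–O, and allylic strain places the allyl chain axial on the isopropyl face.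
- **Return to the route:** A thermal siloxy-Cope rearrangement (1,2-dichlorobenzene, about 200 °C) then gives the bicyclic silyl enol ether F2. HF·pyridine in THF releases the aldehyde while C6–O is still tied to the face of C4–O and with no base present at any stage, which brings the route back at 12.

Step 7.
- **What may go wrong:** The magnesium chelate may open, so that the aldehyde reacts from its dipole-minimised rotamer with the opposite facial sense at C6. The basic reagent may also enolise the hindered aldehyde or trigger retro-aldol cleavage.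
- **Fallback:** It sets out from 12 and delivers the nucleophile from the C4 oxygen itself. Chloro(dimethyl)(2-methylallyl)silane with imidazole in DMF gives the C4 dimethyl(2-methylallyl)silyl ether F3.
- **Return to the route:** TiCl4 in CH2Cl2 at −78 °C triggers an intramolecular Hosomi–Sakurai transfer from the C4 side of the carbonyl group, the same trajectory as in the chelate. Silicon ends up bridging both oxygens in the cyclic dimethylsilylene acetal F4, and HF·pyridine returns the route at 14.

Step 8.
- **What may go wrong:** The free 1,3-diol may bind ruthenium and slow turnover at the 1,1-disubstituted alkene. Oligomerisation through the allyl arm and alkene isomerisation could then compete with closure of the trans-fused seven-membered ring.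
- **Fallback:** It sets out from 14 and masks the homoallylic hydroxyl before the same C8=C9 closure. t-BuMe2SiOTf and 2,6-lutidine at −78 °C silylate only the secondary C6 hydroxyl to give the C6 silyl ether F5.
- **Return to the route:** (H2IMes)(PCy3)Cl2Ru=CHPh in dilute CH2Cl2 closes ring B to the silylated hydroazulene F6, and Bu4NF in THF returns the route at 15.

Further compounds
F1 | step 6 | di-tert-butylsilylene acetal of diol 9 | C=CC[C@@H]1O[Si](C(C)(C)C)(C(C)(C)C)O[C@@]2(C(C)C)CCC(C)=C12
F2 | step 6 | bicyclic di-tert-butylsilylene enol ether of aldehyde 12 | C=CC[C@@]1(C)CC[C@]2(C(C)C)O[Si](C(C)(C)C)(C(C)(C)C)OC=C12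
F3 | step 7 | C4 dimethyl(2-methylallyl)silyl ether of aldehyde 12 | C=CC[C@@]1(C)CC[C@@](O[Si](C)(C)CC(C)=C)(C(C)C)[C@@H]1C=O
F4 | step 7 | cyclic dimethylsilylene acetal of diol 14 | C=CC[C@@]1(C)CC[C@]2(C(C)C)O[Si](C)(C)O[C@@H](CC(C)=C)[C@H]12
F5 | step 8 | C6 tert-butyldimethylsilyl ether of diol 14 | C=CC[C@@]1(C)CC[C@@](O)(C(C)C)[C@@H]1[C@@H](O[Si](C)(C)C(C)(C)C)CC(C)=C
F6 | step 8 | C6 tert-butyldimethylsilyl ether of jaeschkeanadiol 15 | CC1=CC[C@@]2(C)CC[C@@](O)(C(C)C)[C@@H]2[C@@H](O[Si](C)(C)C(C)(C)C)C1
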